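**Plan**
- **Cuts:** first the protecting groups and the C–CHO bond between the two phenol oxygens. Next, in one operation, the aryl C–O bond of the pyran and the C–CHO bond on the neighbouring aryl carbon. Then the ring C=C, the C–CH3 bond of the carbinol carbon, the ketone C–CH2 bond, and the side-chain bonds at C3 and C4 of a dihydrocoumarin.
- **Enabling feature:** the pyran oxygen sits on the methyl-bearing quaternary ring-fusion carbon, which faces the C=C across the ten-membered ring. Its other bond goes to an aromatic carbon whose ring neighbour carries CHO. The oxygen can therefore arrive as a tertiary alkoxide on an aryne, and the carbanion left next door takes up the formyl carbon.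
- **Forward order:** coumarin → 3,4-trans-dihydrocoumarin (a temporary lactone ring) → opened to a Weinreb amide → joined to the terpene-side Grignard reagent → carbinol → ten-membered ring by RCM → pyran ring by the aryne cascade → second CHO → deprotection.
- **Stereochemistry:** the benzylic C comes from Cu-catalysed asymmetric conjugate addition and the ring-fusion CH from trans alkylation of the lactone enolate. The carbinol C comes from Felkin–Anh methyl addition and the CH(CMe2OH) centre from Shi epoxidation with invertive allyl opening. The Z alkene follows from ring strain in the RCM.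

Key step: step 15

Remark: in step 3 the antipode of the ferrocenyl ligand that leads to (S)-5 is used; both antipodes are commercial.

Step 1
Reactants: 1 4-bromoresorcinol; 2 DL-malic acid
Product: 3 6-bromo-7-hydroxycoumarin
Conditions: conc. H2SO4, 100–110 °C; ice water
Reagents that add atoms: none
Why: Von Pechmann condensation: in hot sulfuric acid malic acid loses CO and water to give formylacetic acid, which should attack 1 at C6 (para to one OH, ortho to the other, and less hindered than the site between the two OH groups) and lactonise, as in the classical route to 7-hydroxycoumarin.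

Step 2
Reactants: 3 6-bromo-7-hydroxycoumarin
Product: 4 6-bromo-7-(methoxymethoxy)coumarin
Conditions: MOMCl, K2CO3, acetone, 0 °C → rt
Reagents that add atoms: chloromethyl methyl ether, COCCl
Why: Williamson-type O-alkylation of the acidic 7-OH; the MOM ether withstands every base used later, polarises the aryne of step 15 and directs the lithiation of step 16.

Step 3
Reactants: 4 6-bromo-7-(methoxymethoxy)coumarin
Product: 5 (S)-6-bromo-4-isobutyl-7-(methoxymethoxy)chroman-2-one
Conditions: i-BuMgBr (1.3 equiv), CuBr·SMe2 (5 mol %), reversed-Josiphos ferrocenyl diphosphine (6 mol %), CH2Cl2/t-BuOMe, −75 °C; aq NH4Cl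
Reagents that add atoms: isobutylmagnesium bromide, CC(C)C[Mg]Br
Why: Copper-catalysed asymmetric conjugate addition of a Grignard reagent to a coumarin, a known substrate class for ferrocenyl diphosphine ligands; the chiral copper complex alone chooses the face and sets the benzylic centre as S, and the aryl bromide is inert to an alkyl Grignard reagent at this temperature.

Step 4
Reactants: 6 3-methylbut-3-en-1-ol
Product: 7 4-iodo-2-methylbut-1-ene
Conditions: I2, PPh3, imidazole, CH2Cl2, 0 °C → rt
Reagents that add atoms: iodine, II
Why: Appel iodination of a primary homoallylic alcohol under near-neutral conditions that leave the 1,1-disubstituted alkene in place.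

Step 5
Reactants: 5 (S)-6-bromo-4-isobutyl-7-(methoxymethoxy)chroman-2-one; 7 4-iodo-2-methylbut-1-ene
Product: 9 (3S,4S)-6-bromo-4-isobutyl-7-(methoxymethoxy)-3-(3-methylbut-3-enyl)chroman-2-one (3,4-trans), via lithium enolate 8 (not isolated)
Conditions: LiHMDS (1.05 equiv), THF, −78 °C; 7 (2 equiv), DMPU, −78 → −30 °C
Reagents that add atoms: none
Why: Alkylation of a lactone lithium enolate: the C4 isobutyl group stands pseudoaxial to avoid the peri hydrogen and shields one face of the flat enolate, so the iodide should enter trans and set C3 as S, and the trans isomer is also the more stable one should any epimerisation occur.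

Step 6
Reactants: 9 (3S,4S)-trans-lactone
Product: 10 (2S,3S)-3-[5-bromo-2-hydroxy-4-(methoxymethoxy)phenyl]-N-methoxy-N,5-dimethyl-2-(3-methylbut-3-enyl)hexanamide
Conditions: MeNH(OMe)·HCl, i-PrMgCl, THF, −20 → 0 °C; aq NH4Cl
Reagents that add atoms: N,O-dimethylhydroxylamine hydrochloride, CNOC.Cl
Why: Weinreb aminolysis of an aryl ester with the chloromagnesium amide, which opens the activated lactone below the temperature at which the alpha centre could enolise and frees the phenol.

Step 7
Reactants: 10 phenolic Weinreb amide
Product: 11 (2S,3S)-3-[5-bromo-2,4-bis(methoxymethoxy)phenyl]-N-methoxy-N,5-dimethyl-2-(3-methylbut-3-enyl)hexanamide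
Conditions: MOMCl, K2CO3, DMF, 0 °C → rt
Reagents that add atoms: chloromethyl methyl ether, COCCl
Why: O-alkylation of the phenoxide; the second MOM ether completes the 2,4-dialkoxy-5-bromo pattern that the aryne step requires.

Step 8
Reactants: 12 5-chloro-2-methylpent-2-ene
Product: 13 (R)-3-(2-chloroethyl)-2,2-dimethyloxirane
Conditions: D-fructose-derived Shi ketone (0.3 equiv), Oxone, K2CO3, Bu4NHSO4, MeCN–CH2(OMe)2/aq Na2B4O7–EDTA buffer, 0 °C
Reagents that add atoms: potassium peroxymonosulfate (Oxone), [K+].[O-]S(=O)(=O)OO
Why: Shi epoxidation: the dioxirane of the D-fructose-derived ketone transfers oxygen to trisubstituted alkenes through a spiro transition state, which for a Me2C=CH–CH2R alkene should give the (R)-epoxide.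

Step 9
Reactants: 13 (R)-3-(2-chloroethyl)-2,2-dimethyloxirane
Product: 14 (S)-3-(2-chloroethyl)-2-methylhex-5-en-2-ol
Conditions: allylMgCl (2 equiv), CuI (10 mol %), THF, −30 → 0 °C; aq NH4Cl
Reagents that add atoms: allylmagnesium chloride, C=CC[Mg]Cl
Why: Copper-catalysed SN2 opening of a trisubstituted epoxide at its less substituted carbon with inversion, which turns the C–O stereocentre into the C-allyl stereocentre of the target, while a primary alkyl chloride does not couple under these conditions.

Step 10
Reactants: 14 (S)-3-(2-chloroethyl)-2-methylhex-5-en-2-ol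
Product: 15 (S)-{[3-(2-chloroethyl)-2-methylhex-5-en-2-yl]oxy}triethylsilane
Conditions: TESOTf, 2,6-lutidine, CH2Cl2, 0 °C
Reagents that add atoms: triethylsilyl triflate, CC[Si](CC)(CC)OS(=O)(=O)C(F)(F)F
Why: Silylation of a hindered tertiary alcohol with a silyl triflate; the TES ether survives the organometallic bases and falls in the final acid step.

Step 11
Reactants: 15 chloro TES ether
Product: 16 (S)-triethyl{[3-(2-iodoethyl)-2-methylhex-5-en-2-yl]oxy}silane
Conditions: NaI, butan-2-one, 80 °C
Reagents that add atoms: sodium iodide, [Na+].[I-]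
Why: Finkelstein exchange driven by precipitation of NaCl, giving the iodide needed for clean halogen–lithium exchange.

Step 12
Reactants: 16 iodide; 11 bis-MOM Weinreb amide
Product: 19 (5S,9R)-5-{(1S)-1-[5-bromo-2,4-bis(methoxymethoxy)phenyl]-3-methylbutyl}-2-methyl-9-[2-(triethylsilyloxy)propan-2-yl]dodeca-1,11-dien-6-one, via alkyllithium 17 (not isolated), via alkylmagnesium bromide 18 (not isolated)
Conditions: t-BuLi (2.1 equiv), Et2O/pentane, −78 °C; MgBr2·OEt2, −78 → 0 °C; 11, THF, 0 °C → rt; aq NH4Cl
Reagents that add atoms: none
Why: Iodine–lithium exchange at −78 °C (too cold for 5-exo carbolithiation of the hexenyl chain), transmetalation to magnesium so that the aryl bromide of 11 is not exchanged, and Weinreb ketone synthesis, whose chelated adduct stops at the ketone and leaves the alpha centre intact.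

Step 13
Reactants: 19 dienyl ketone
Product: 20 (5S,6R,9R)-5-{(1S)-1-[5-bromo-2,4-bis(methoxymethoxy)phenyl]-3-methylbutyl}-2,6-dimethyl-9-[2-(triethylsilyloxy)propan-2-yl]dodeca-1,11-dien-6-ol
Conditions: MeLi, anhydrous CeCl3, THF, −78 °C; aq NH4Cl
Reagents that add atoms: methyllithium, C[Li]
Why: Organocerium 1,2-addition to an enolisable hindered ketone under Felkin–Anh control: the branched 1-aryl-3-methylbutyl group lies anti to the incoming methyl, which passes the alpha hydrogen, and this should give the (R)-carbinol with OH gauche to the benzylic arm.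

Step 14
Reactants: 20 dienyl carbinol
Product: 21 (1R,2S,5Z,8R)-2-{(1S)-1-[5-bromo-2,4-bis(methoxymethoxy)phenyl]-3-methylbutyl}-1,5-dimethyl-8-[2-(triethylsilyloxy)propan-2-yl]cyclodec-5-en-1-ol
Conditions: Hoveyda–Grubbs II (10 mol %, in portions), 1,4-benzoquinone (20 mol %), toluene (1 mM), 80 °C, argon sparge
Reagents that add atoms: none
Why: Ring-closing metathesis of a monosubstituted and a 1,1-disubstituted alkene at high dilution; the three branched ring carbons favour folded conformers, and in a ten-membered ring the Z trisubstituted alkene is much less strained than the E isomer, so Z should result.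

Step 15
Reactants: 21 bromoaryl cyclodecenol
Product: 24 monoformyl chroman-fused (Z)-cyclodecene (pyran closed between the carbinol oxygen and aryl C6; CHO on the former C–Br carbon), via aryne lithium alkoxide 22 (not isolated), via aryllithium 23 (not isolated)
Conditions: LiTMP (3 equiv, from TMPH and n-BuLi), THF, −78 → −40 °C; DMF (8 equiv), −78 → 0 °C; aq NH4Cl
Reagents that add atoms: N,N-dimethylformamide, CN(C)C=O
Why: LiTMP first forms the lithium alkoxide and then, held close by mixed aggregation with it, removes the one ring hydrogen next to bromine; loss of LiBr gives the 3-alkoxyaryne 22, the tethered tertiary alkoxide adds to the aryne carbon beside the benzylic arm, and DMF formylates the aryllithium 23 left on the carbon beside OMOM. The closest known reaction type is the anionic aryne cyclisation of a tethered heteroatom nucleophile followed by electrophile capture of the new aryllithium, which is also practised with LiTMP-generated arynes because tetramethylpiperidine is too hindered to protonate a chelated aryllithium quickly at low temperature. The pyran ring closes in the 6-exo-dig mode, the second aryne carbon staying outside the new ring. No stereocentre is created, and since the carbinol carbon keeps its oxygen throughout, its configuration carries over unchanged and the transannular alkene never meets a cationic centre. The selectivity at stake is which aryne carbon takes the oxygen: the sigma-withdrawing OMOM group favours build-up of charge on the carbon beside it, and the three-carbon tether can reach only the other one, so both effects agree. Deprotonation in place of bromine–lithium exchange is secured by the amide base, while metalation between the two MOM ethers is reversible under these conditions and is drained by the irreversible loss of LiBr.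

Step 16
Reactants: 24 monoformyl chroman
Product: 27 diformyl chroman-fused (Z)-cyclodecene (bis-MOM, TES), via lithium amino alkoxide 25 (not isolated), via ring-lithiated amino alkoxide 26 (not isolated)
Conditions: LiN(Me)CH2CH2NMe2 (1.2 equiv, from the amine and n-BuLi), THF, −20 °C; n-BuLi (3 equiv), −20 → 0 °C; DMF, −78 °C → rt; aq NH4Cl
Reagents that add atoms: N,N-dimethylformamide, CN(C)C=O
Why: In situ alpha-amino alkoxide protection of the aldehyde followed by directed ortho-lithiation: the only ring hydrogen left lies between two MOM ethers, so butyllithium can metalate only there, DMF delivers the second formyl group and work-up frees the first.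

Step 17
Reactants: 27 protected dialdehyde
Product: 28 target CNP0570248.1
Conditions: 3 M aq HCl, THF, rt → 40 °C
Reagents that add atoms: none
Why: Acid hydrolysis of the two acetal-type ethers and the silyl ether: MOM ethers flanked by formyl groups release acidic, strongly hydrogen-bonded phenols and should cleave under acid mild enough to spare the tertiary alcohol, the alkene and the tertiary alkyl aryl ether.

**Compound list**
1 | 4-bromoresorcinol | Oc1ccc(Br)c(O)c1 | starting material
2 | DL-malic acid | OC(=O)CC(O)C(=O)O | starting material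
3 | 6-bromo-7-hydroxycoumarin | O=C1C=Cc2cc(Br)c(O)cc2O1 | intermediate
4 | 6-bromo-7-(methoxymethoxy)coumarin | O=C1C=Cc2cc(Br)c(OCOC)cc2O1 | intermediate
5 | (S)-6-bromo-4-isobutyl-7-(methoxymethoxy)chroman-2-one | O=C1C[C@H](CC(C)C)c2cc(Br)c(OCOC)cc2O1 | intermediate
6 | 3-methylbut-3-en-1-ol | CC(=C)CCO | starting material
7 | 4-iodo-2-methylbut-1-ene | CC(=C)CCI | intermediate
8 | lithium enolate of 5 | [Li]OC1=C[C@H](CC(C)C)c2cc(Br)c(OCOC)cc2O1 | intermediate
9 | (3S,4S)-6-bromo-4-isobutyl-7-(methoxymethoxy)-3-(3-methylbut-3-enyl)chroman-2-one | O=C1[C@@H](CCC(C)=C)[C@H](CC(C)C)c2cc(Br)c(OCOC)cc2O1 | intermediate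
10 | (2S,3S) phenolic Weinreb amide | CON(C)C(=O)[C@@H](CCC(C)=C)[C@H](CC(C)C)c1cc(Br)c(OCOC)cc1O | intermediate
11 | (2S,3S) bis-MOM Weinreb amide | CON(C)C(=O)[C@@H](CCC(C)=C)[C@H](CC(C)C)c1cc(Br)c(OCOC)cc1OCOC | intermediate
12 | 5-chloro-2-methylpent-2-ene | CC(C)=CCCCl | starting material
13 | (R)-3-(2-chloroethyl)-2,2-dimethyloxirane | ClCC[C@H]1OC1(C)C | intermediate
14 | (S)-3-(2-chloroethyl)-2-methylhex-5-en-2-ol | ClCC[C@H](CC=C)C(C)(C)O | intermediate
15 | TES ether of 14 | ClCC[C@H](CC=C)C(C)(C)O[Si](CC)(CC)CC | intermediate
16 | (S)-iodide | ICC[C@H](CC=C)C(C)(C)O[Si](CC)(CC)CC | intermediate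
17 | alkyllithium from 16 | [Li]CC[C@H](CC=C)C(C)(C)O[Si](CC)(CC)CC | intermediate
18 | alkylmagnesium bromide from 17 | Br[Mg]CC[C@H](CC=C)C(C)(C)O[Si](CC)(CC)CC | intermediate
19 | (5S,9R,1'S) dienyl ketone | C=CC[C@H](C(C)(C)O[Si](CC)(CC)CC)CCC(=O)[C@@H](CCC(C)=C)[C@H](CC(C)C)c1cc(Br)c(OCOC)cc1OCOC | intermediate
20 | (5S,6R,9R,1'S) dienyl tertiary alcohol | C=CC[C@H](C(C)(C)O[Si](CC)(CC)CC)CC[C@@](C)(O)[C@H]([C@H](CC(C)C)c1cc(Br)c(OCOC)cc1OCOC)CCC(C)=C | intermediate
21 | (1R,2S,5Z,8R,1'S) bromoaryl cyclodecenol (aryne precursor) | C/C1=C/C[C@H](C(C)(C)O[Si](CC)(CC)CC)CC[C@@](C)(O)[C@H]([C@H](CC(C)C)c2cc(Br)c(OCOC)cc2OCOC)CC1 | intermediate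
22 | aryne lithium alkoxide | C/C1=C/C[C@H](C(C)(C)O[Si](CC)(CC)CC)CC[C@@](C)(O[Li])[C@H]([C@H](CC(C)C)C2=C(OCOC)C=C(OCOC)C#C2)CC1 | intermediate
23 | chroman aryllithium | C/C1=C/C[C@H](C(C)(C)O[Si](CC)(CC)CC)CC[C@@]2(C)Oc3c([Li])c(OCOC)cc(OCOC)c3[C@@H](CC(C)C)[C@@H]2CC1 | intermediate
24 | monoformyl chroman-fused (Z)-cyclodecene | C/C1=C/C[C@H](C(C)(C)O[Si](CC)(CC)CC)CC[C@@]2(C)Oc3c(C=O)c(OCOC)cc(OCOC)c3[C@@H](CC(C)C)[C@@H]2CC1 | intermediate
25 | lithium alpha-amino alkoxide of 24 | C/C1=C/C[C@H](C(C)(C)O[Si](CC)(CC)CC)CC[C@@]2(C)Oc3c(C(O[Li])N(C)CCN(C)C)c(OCOC)cc(OCOC)c3[C@@H](CC(C)C)[C@@H]2CC1 | intermediate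
26 | ring-lithiated 25 | C/C1=C/C[C@H](C(C)(C)O[Si](CC)(CC)CC)CC[C@@]2(C)Oc3c(C(O[Li])N(C)CCN(C)C)c(OCOC)c([Li])c(OCOC)c3[C@@H](CC(C)C)[C@@H]2CC1 | intermediate
27 | diformyl chroman, bis-MOM, TES | C/C1=C/C[C@H](C(C)(C)O[Si](CC)(CC)CC)CC[C@@]2(C)Oc3c(C=O)c(OCOC)c(C=O)c(OCOC)c3[C@@H](CC(C)C)[C@@H]2CC1 | intermediate
28 | CNP0570248.1 | C/C1=C/C[C@H](C(C)(C)O)CC[C@@]2(C)Oc3c(C=O)c(O)c(C=O)c(O)c3[C@@H](CC(C)C)[C@@H]2CC1 | target

**Count:** 17 steps in total. The longest linear sequence is 12 steps (1–3, 5–7, 12–17).

**Steps most likely to fail**

**Step 15.**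
- Risk: the aryl anion may not survive until DMF is added. It can be lost by proton transfer from tetramethylpiperidine or by migration to the site between the two MOM ethers. Removal of the crowded ring hydrogen may also be slow.
- Fallback: ring closure and formylation are separated, starting from 21.
- The LiTMP aryne cyclisation is run to completion and quenched with methanol to give the unformylated chroman F1.
- Directed ortho-lithiation (n-BuLi, TMEDA) between the two MOM ethers, then DMF, gives the regioisomeric monoaldehyde F2.
- The aldehyde is masked as in step 16. s-BuLi then lithiates the last ring hydrogen, which lies between OMOM and the pyran oxygen, and DMF brings the material back to the route at 27.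

**Step 14.**
- Risk: oligomerisation may win over closure of the flexible chain, or control of the alkene geometry may be poor.
- Fallback: the order of the two ring closures is reversed, starting from 20.
- The LiTMP/DMF cascade is run on the open-chain carbinol and gives the 2,3-trans-disubstituted formyl chroman diene F3.
- In F3 the rigid pyran holds the two olefinic arms gauche to each other. Ring-closing metathesis on this template returns to the route at 24.

**Step 13.**
- Risk: facial selectivity may be poor in the flexible ketone.

**Further compounds**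
F1 | step 15 | unformylated chroman-fused (Z)-cyclodecene | C/C1=C/C[C@H](C(C)(C)O[Si](CC)(CC)CC)CC[C@@]2(C)Oc3cc(OCOC)cc(OCOC)c3[C@@H](CC(C)C)[C@@H]2CC1
F2 | step 15 | regioisomeric monoaldehyde (CHO between the MOM ethers) | C/C1=C/C[C@H](C(C)(C)O[Si](CC)(CC)CC)CC[C@@]2(C)Oc3cc(OCOC)c(C=O)c(OCOC)c3[C@@H](CC(C)C)[C@@H]2CC1
F3 | step 14 | 2,3-trans-disubstituted formyl chroman diene | C=CC[C@H](C(C)(C)O[Si](CC)(CC)CC)CC[C@@]1(C)Oc2c(C=O)c(OCOC)cc(OCOC)c2[C@@H](CC(C)C)[C@@H]1CCC(C)=C
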